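In amounts, each electrophile that reacts asks for two acids to be carried off: the one it sets free and the one taken from the protonated nucleophile to free the nucleophile.

    nucleophile + acid set free ⇌ protonated nucleophile, settled at all times (K1 = 2.3 × 10⁵ /M)
    acid set free → by-product carried off (k2 = 0.32 /s)
    electrophile + nucleophile → acid set free + product (k3 = 3.2 /M/s)
    acid set free + free base ⇌ salt of the base (K4 = 6.9 × 10⁵ /M, k4 = 72 /M/s)

all flasks: electrophile 20 mM; protonated nucleophile 1.10 equiv; time 15 min

| flask | free base |
|---|---|
| summer | 1.00 equiv |
| dusk | 2.00 equiv |

- part of the electrophile that has reacted at the end, summer
- part of the electrophile that has reacted at the end, dusk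
- what raising the equivalents of free base from its lowest to its highest value here does to the part of the electrophile that has reacted (changes below 5 percentage points count as none) (it rises / no change / it falls)

**Nucleophile level.** Acid leaves with the rate constant r, which is 0.32 /s plus 72 /M/s times [free base]. The two-acid count makes r[acid set free] equal 2·3.2 /M/s[electrophile][nucleophile], and the balance ties [nucleophile][acid set free] to [protonated nucleophile]/2.3 × 10⁵ /M. Protonated nucleophile and electrophile fall about one for one, which keeps their difference and lets their ratio climb from the charged 1.10; this reckoning holds the ratio at that value as a simplification, and the amounts cancel. [nucleophile] is then the square root of 1.10·r/(2·2.3 × 10⁵ /M·3.2 /M/s). The electrophile decays pseudo-first-order, with half-life ln 2/(3.2 /M/s[nucleophile]).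

**Start of the curve.** In summer r begins at 1.76 /s, which gives 1.15 mM of nucleophile. The electrophile therefore falls at 4.40 mM/min, with half-life 3.15 min.

**The knee.** When half the electrophile has reacted, one equivalent of acid has had to go. Summer's base is then taken to have sunk to the crossing at 4.44 mM, where base and by-product step take acid equally. There r is 0.640 /s, which gives 0.692 mM of nucleophile and 5.22 min, the mid-run half-life. Summer's 15 min holds 2.87 of these, so 86.4% has reacted.

**Dusk.** Dusk is taken to keep 20.0 mM of base at that point, so its mid-run half-life is reckoned at 3.15 min, shorter than summer's. That makes 4.76 half-lives and 96.3% reacted. With the base step out of play, r is 0.32 /s and the half-life 7.38 min.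

**Result.** The forecast gave 86% and 95%, it rises, since with less base “the slower by-product step has to carry the acid removal”. The simulation gives 86.1% for summer and 94.9% for dusk, so it rises, by 8.8 percentage points.

**Base step.** The gap comes from the difference in equivalents of free base, acting through the base step. Left out, it takes dusk from 94.9% to 76.3% and the gap to 0 points. The count there is 2.03 half-lives of 7.38 min, or 75.6% reacted. The neighbour of summer with 4.40 equiv of protonated nucleophile has its mid-run half-life shortened by the square root of the equivalents, to 2.61 min. That gives 5.75 half-lives and 98.1% reacted; the simulation gives >99.9%, with nucleophile at 8.40 mM.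

Its constants are assumed; the rest is arithmetic.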